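Ring A is closed last, across C3–C4. The C2 ketone with its β-methyl group (C15 on C4) is treated as an opened cyclopropyl ketone: a vinyl group on the quaternary C5 (C4=C15) and a propargyl group on C10 (C1–C2≡C3) are joined when an α-oxo gold carbene, made at C3 by oxidation of the alkyne, cyclopropanates the vinyl group. One operation forms C3–C4 (ring A) and C3–C15, installs the C2 carbonyl and sets C4; SmI2 then cuts C3–C15 to free the methyl group. The precursor is a fully decorated ring B, made from (+)-3-carene by cleaving its cyclopropane.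

Key step: step 9

Numbering used throughout (eremophilane): ring A = C1, C2 (ketone), C3, C4 (methyl C15), C5 (methyl C14), C10; ring B = C5, C6, C7 (isopropenyl), C8 (acetate), C9 (3-methylbut-2-enoate), C10. The rings are cis-fused, and the two methyl groups, H-10 and the isopropenyl group are on one face, with both ester oxygens on the other. Locants inside systematic names are those of the name.

Assumption: commercial (+)-3-carene is the (1S,6R) enantiomer; its C1 becomes C7 of the target with the required R configuration.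

Step 1
Reactants: 1 (+)-3-carene
Product: 2 (1R,6S)-4,7,7-trimethylbicyclo[4.1.0]hept-3-en-2-one (car-3-en-5-one)
Conditions: t-BuOOH, CrO3 (cat.), CH2Cl2, rt
Reagents that add atoms: tert-butyl hydroperoxide, CC(C)(C)OO
Why: Chromium-catalysed allylic oxidation should attack the ring methylene next to the unsubstituted alkene carbon and give the β-methyl enone; no stereocentre is touched.

Step 2
Reactants: 2 (1R,6S)-4,7,7-trimethylbicyclo[4.1.0]hept-3-en-2-one
Product: 3 (5S)-3-methyl-5-(prop-1-en-2-yl)cyclohex-2-en-1-one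
Conditions: degassed Ph2O, sealed tube, 250 °C
Reagents that add atoms: none
Why: Retro-ene reaction (homo-1,5-hydrogen shift) of a cis-alkyl cyclopropyl ketone: a hydrogen of the C7 methyl group syn to the six-membered ring passes to the carbonyl oxygen through a six-membered transition state while the C1–C7 bond breaks, and the dienol tautomerises to the enone, so the isopropenyl group forms regiospecifically and the remaining stereocentre is untouched.

Step 3
Reactants: 3 (5S)-3-methyl-5-(prop-1-en-2-yl)cyclohex-2-en-1-one; 4 vinylmagnesium bromide; 5 3-bromo-1-(trimethylsilyl)prop-1-yne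
Product: 7 (2R,3R,5S)-3-ethenyl-3-methyl-5-(prop-1-en-2-yl)-2-[3-(trimethylsilyl)prop-2-yn-1-yl]cyclohexan-1-one (major C2 epimer), via bromomagnesium enolate 6 (not isolated)
Conditions: CuBr·SMe2 (10 mol %), THF, −40 °C; then DMPU, −40 °C → rt
Reagents that add atoms: none
Why: Tandem conjugate addition–enolate alkylation: the copper-catalysed 1,4-addition occurs axially and anti to the isopropenyl group (trans-3,5 rule for 5-substituted cyclohexenones), which sets the quaternary C5, and the regiodefined enolate is C-alkylated by the propargylic bromide, expected mainly anti to the new axial vinyl group.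

Step 4
Reactants: 7 (2R,3R,5S)-3-ethenyl-3-methyl-5-(prop-1-en-2-yl)-2-[3-(trimethylsilyl)prop-2-yn-1-yl]cyclohexan-1-one
Product: 8 (2S,3R,5S)-3-ethenyl-3-methyl-5-(prop-1-en-2-yl)-2-(prop-2-yn-1-yl)cyclohexan-1-one
Conditions: K2CO3, MeOH, rt → 40 °C
Reagents that add atoms: none
Why: Methanolysis of the C(sp)–Si bond and base-mediated epimerisation of the enolisable C2 (C10) should favour the isomer with the propargyl group equatorial, cis to the axial vinyl group, because the ring is locked by the equatorial isopropenyl and methyl groups and the other epimer must carry the side chain axially; the minor epimer can be re-submitted.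

Step 5
Reactants: 8 (2S,3R,5S)-3-ethenyl-3-methyl-5-(prop-1-en-2-yl)-2-(prop-2-yn-1-yl)cyclohexan-1-one
Product: 10 (2S,3R,5R,6S)-6-bromo-3-ethenyl-3-methyl-5-(prop-1-en-2-yl)-2-(prop-2-yn-1-yl)cyclohexan-1-one, via trimethylsilyl enol ether 9 (not isolated)
Conditions: Me3SiOTf, Et3N, CH2Cl2, 0 °C; then NBS, THF, −78 °C
Reagents that add atoms: N-bromosuccinimide, O=C1CCC(=O)N1Br; trimethylsilyl triflate, C[Si](C)(C)OS(=O)(=O)C(F)(F)F (its silyl group stays only in 9)
Why: Soft enolisation should give the less hindered enol ether toward C8 (the other α-carbon is a methine beside the quaternary carbon), and electrophilic bromination of it by axial attack on the face opposite the axial vinyl group gives the axial bromide cis to the isopropenyl group.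

Step 6
Reactants: 10 (2S,3R,5R,6S)-6-bromo-3-ethenyl-3-methyl-5-(prop-1-en-2-yl)-2-(prop-2-yn-1-yl)cyclohexan-1-one
Product: 11 (1R,3S,4R,6R)-4-ethenyl-4-methyl-2-oxo-6-(prop-1-en-2-yl)-3-(prop-2-yn-1-yl)cyclohexyl acetate
Conditions: KOAc, 18-crown-6 (cat.), MeCN, rt
Reagents that add atoms: potassium acetate, CC(=O)[O-].[K+]
Why: SN2 displacement of the carbonyl-activated axial bromide goes with inversion and places the acetoxy group equatorial, trans to the isopropenyl group, which is also the more stable epimer of this enolisable centre.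

Step 7
Reactants: 11 (1R,3S,4R,6R)-4-ethenyl-4-methyl-2-oxo-6-(prop-1-en-2-yl)-3-(prop-2-yn-1-yl)cyclohexyl acetate
Product: 12 (1R,2S,3S,4R,6R)-4-ethenyl-2-hydroxy-4-methyl-6-(prop-1-en-2-yl)-3-(prop-2-yn-1-yl)cyclohexyl acetate
Conditions: LiBH(s-Bu)3, THF, −78 °C; AcOH, −78 °C
Reagents that add atoms: none
Why: Substrate-controlled ketone reduction: the bulky hydride attacks from the equatorial direction because the axial trajectory is blocked by the syn-axial vinyl group, which gives the axial C9 alcohol cis to the acetate, and the cold quench suppresses acetyl migration.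

Step 8
Reactants: 12 (1R,2S,3S,4R,6R)-4-ethenyl-2-hydroxy-4-methyl-6-(prop-1-en-2-yl)-3-(prop-2-yn-1-yl)cyclohexyl acetate; 13 3-methylbut-2-enoyl chloride
Product: 14 (1S,2S,3R,5R,6R)-6-(acetyloxy)-3-ethenyl-3-methyl-5-(prop-1-en-2-yl)-2-(prop-2-yn-1-yl)cyclohexyl 3-methylbut-2-enoate
Conditions: pyridine, DMAP (cat.), CH2Cl2, 0 → 40 °C
Reagents that add atoms: none
Why: DMAP-catalysed acylation of the remaining axial secondary alcohol; pyridine as the only base avoids ketene formation and deconjugation of the unsaturated acyl group.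

Step 9
Reactants: 14 (1S,2S,3R,5R,6R)-6-(acetyloxy)-3-ethenyl-3-methyl-5-(prop-1-en-2-yl)-2-(prop-2-yn-1-yl)cyclohexyl 3-methylbut-2-enoate
Product: 15 (1aR,3aS,4S,5R,6R,7aR,7bS)-5-(acetyloxy)-7a-methyl-2-oxo-6-(prop-1-en-2-yl)decahydro-1H-cyclopropa[a]naphthalen-4-yl 3-methylbut-2-enoate (the target skeleton with C15 bonded to both C4 and C3)
Conditions: AuCl[P(1-Ad)2(C6H4-2-morpholino)] (5 mol %), AgNTf2 (5 mol %), 8-methylquinoline N-oxide (slow addition), PhCl, rt
Reagents that add atoms: 8-methylquinoline N-oxide, Cc1cccc2ccc[n+]([O-])c12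
Why: Cationic gold activates the terminal alkyne, the N-oxide adds to the internal carbon C2 and loses 8-methylquinoline, and the α-oxo gold carbene formed at C3 adds to the vinyl group C4=C15. The closest known reaction type is the oxidative gold-catalysed cyclopropanation of terminal enynes, in which the alkyne stands in for an α-diazo ketone. Ring A is closed by the C3–C4 bond in a [2+1] addition that is exo for the six-membered ring (a bicyclo[4.1.0]heptan-2-one), and the temporary cyclopropane is closed by C3–C15. C4 is set by the substrate: on the chair of ring B the vinyl group is axial and the C10 tether equatorial, so the carbene can reach the alkene only from the face next to the C5 methyl group, and the vinyl rotamer with C15 turned away from C10 and from the axial C9 ester should be preferred, which places C15, the later methyl group, cis to the C5 methyl group; C3 follows because the cyclopropane must be cis-fused. The step needs chemoselectivity for carbene transfer to this alkene over enyne cycloisomerisation, a second oxidation and C–H insertion, which the P,N ligand (a less electrophilic carbene), slow addition of the oxidant, the fact that only the vinyl group offers a six-membered ring, and the deactivating acyloxy group on C9 are expected to secure.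

Step 10
Reactants: 15 (1aR,3aS,4S,5R,6R,7aR,7bS)-5-(acetyloxy)-7a-methyl-2-oxo-6-(prop-1-en-2-yl)decahydro-1H-cyclopropa[a]naphthalen-4-yl 3-methylbut-2-enoate
Product: 16 (1S,2R,3R,4aR,5S,8aS)-2-(acetyloxy)-4a,5-dimethyl-7-oxo-3-(prop-1-en-2-yl)decahydronaphthalen-1-yl 3-methylbut-2-enoate (CNP0150397.1)
Conditions: SmI2 (2.5 equiv), t-BuOH (2 equiv), THF–DMPU, −78 → 0 °C
Reagents that add atoms: none
Why: Reductive cleavage of a cyclopropyl ketone under stereoelectronic control: in the ketyl the exocyclic C3–C15 bond, which overlaps the carbonyl π system, should break in preference to the ring bond C3–C4, and reduction and protonation of the primary carbon and of the samarium enolate leave the C4 methyl group with C4 unchanged.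

Compound list
1 | (+)-3-carene, (1S,6R)-3,7,7-trimethylbicyclo[4.1.0]hept-3-ene | CC1=CC[C@@H]2[C@H](C1)C2(C)C | starting material
2 | (1R,6S)-4,7,7-trimethylbicyclo[4.1.0]hept-3-en-2-one | CC1=CC(=O)[C@@H]2[C@H](C1)C2(C)C | intermediate
3 | (5S)-3-methyl-5-(prop-1-en-2-yl)cyclohex-2-en-1-one | CC1=CC(=O)C[C@H](C1)C(C)=C | intermediate
4 | vinylmagnesium bromide | C=C[Mg]Br | starting material
5 | 3-bromo-1-(trimethylsilyl)prop-1-yne | C[Si](C)(C)C#CCBr | starting material
6 | bromomagnesium (3R,5S)-3-ethenyl-3-methyl-5-(prop-1-en-2-yl)cyclohex-1-en-1-olate | C=C(C)[C@H]1C[C@@](C=C)(C)C=C(O[Mg]Br)C1 | intermediate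
7 | (2R,3R,5S)-3-ethenyl-3-methyl-5-(prop-1-en-2-yl)-2-[3-(trimethylsilyl)prop-2-yn-1-yl]cyclohexan-1-one | C=C(C)[C@H]1C[C@@](C=C)(C)[C@@H](CC#C[Si](C)(C)C)C(=O)C1 | intermediate
8 | (2S,3R,5S)-3-ethenyl-3-methyl-5-(prop-1-en-2-yl)-2-(prop-2-yn-1-yl)cyclohexan-1-one | C=C(C)[C@H]1C[C@@](C=C)(C)[C@H](CC#C)C(=O)C1 | intermediate
9 | {[(3S,5R,6S)-5-ethenyl-5-methyl-3-(prop-1-en-2-yl)-6-(prop-2-yn-1-yl)cyclohex-1-en-1-yl]oxy}trimethylsilane | C=C(C)[C@H]1C[C@@](C=C)(C)[C@H](CC#C)C(O[Si](C)(C)C)=C1 | intermediate
10 | (2S,3R,5R,6S)-6-bromo-3-ethenyl-3-methyl-5-(prop-1-en-2-yl)-2-(prop-2-yn-1-yl)cyclohexan-1-one | C=C(C)[C@H]1C[C@@](C=C)(C)[C@H](CC#C)C(=O)[C@H]1Br | intermediate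
11 | (1R,3S,4R,6R)-4-ethenyl-4-methyl-2-oxo-6-(prop-1-en-2-yl)-3-(prop-2-yn-1-yl)cyclohexyl acetate | C=C(C)[C@H]1C[C@@](C=C)(C)[C@H](CC#C)C(=O)[C@@H]1OC(C)=O | intermediate
12 | (1R,2S,3S,4R,6R)-4-ethenyl-2-hydroxy-4-methyl-6-(prop-1-en-2-yl)-3-(prop-2-yn-1-yl)cyclohexyl acetate | C=C(C)[C@H]1C[C@@](C=C)(C)[C@H](CC#C)[C@H](O)[C@@H]1OC(C)=O | intermediate
13 | 3-methylbut-2-enoyl chloride | CC(C)=CC(Cl)=O | starting material
14 | (1S,2S,3R,5R,6R)-6-(acetyloxy)-3-ethenyl-3-methyl-5-(prop-1-en-2-yl)-2-(prop-2-yn-1-yl)cyclohexyl 3-methylbut-2-enoate | C=C(C)[C@H]1C[C@@](C=C)(C)[C@H](CC#C)[C@H](OC(=O)C=C(C)C)[C@@H]1OC(C)=O | intermediate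
15 | (1aR,3aS,4S,5R,6R,7aR,7bS)-5-(acetyloxy)-7a-methyl-2-oxo-6-(prop-1-en-2-yl)decahydro-1H-cyclopropa[a]naphthalen-4-yl 3-methylbut-2-enoate | C=C(C)[C@H]1C[C@@]2(C)[C@H](CC(=O)[C@@H]3C[C@H]23)[C@H](OC(=O)C=C(C)C)[C@@H]1OC(C)=O | intermediate
16 | (1S,2R,3R,4aR,5S,8aS)-2-(acetyloxy)-4a,5-dimethyl-7-oxo-3-(prop-1-en-2-yl)decahydronaphthalen-1-yl 3-methylbut-2-enoate | C=C(C)[C@H]1C[C@@]2(C)[C@H](CC(=O)C[C@@H]2C)[C@H](OC(=O)C=C(C)C)[C@@H]1OC(C)=O | target

Total step count: 10. Longest linear sequence: 10 steps (1 → 16).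

Steps most likely to fail

Step 9. Carbene transfer may be outrun by gold-mediated cycloisomerisation of the enyne or by a second oxidation of the carbene, and the oxidant may be used up unproductively. The carbene would then be generated from a diazo ketone. Setting out from 14, mercury-catalysed hydration of the alkyne (Hg(OTf)2 cat., tetramethylurea, MeCN–H2O) gives the methyl ketone (1S,2S,3R,5R,6R)-6-(acetyloxy)-3-ethenyl-3-methyl-2-(2-oxopropyl)-5-(prop-1-en-2-yl)cyclohexyl 3-methylbut-2-enoate F1. Kinetic enolisation on the methyl side (LiN(SiMe3)2, −78 °C) and acylation with CF3CO2CH2CF3 gives the trifluoromethyl β-diketone F2. Deacylative diazo transfer (MsN3, Et3N, H2O, MeCN) converts it into the α-diazo ketone F3. Rh2(OAc)4 in CH2Cl2 should then effect the classical intramolecular cyclopropanation of the vinyl group, and the route is rejoined at 15.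

Step 2. The thermal hydrogen shift may be too slow in the rigid bicyclic ketone and be overtaken by unselective isomerisation or decomposition at the temperature it needs. Polar cleavage of the same cyclopropane bond is the alternative. From 2, homoconjugate opening with Me3SiI (Me3SiCl, NaI, MeCN, 0 °C) gives the tertiary iodide as its silyl dienol ether {[(3S)-3-(2-iodopropan-2-yl)-5-methylcyclohexa-1,5-dien-1-yl]oxy}trimethylsilane F4, in which the masked enol cannot re-close the ring. DBU then eliminates hydrogen iodide to give the isopropenyl silyl dienol ether {[(3S)-5-methyl-3-(prop-1-en-2-yl)cyclohexa-1,5-dien-1-yl]oxy}trimethylsilane F5; any isopropylidene isomer would have to be separated. Mild acid hydrolysis returns to 3.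

Step 4. The equilibrium at C10 may lie too close to an even mixture, so that too little of the cis epimer is obtained. The centre can instead be set by protonating an enolate that already carries the side chain. From 3, the conjugate addition of 4 is repeated, but the enolate is trapped with dimethylmethyleneiminium iodide to give the Mannich base (3R,5S)-2-[(dimethylamino)methyl]-3-ethenyl-3-methyl-5-(prop-1-en-2-yl)cyclohexan-1-one F6. N-Methylation (MeI) and elimination (NaHCO3) give the enone (3R,5S)-3-ethenyl-3-methyl-2-methylidene-5-(prop-1-en-2-yl)cyclohexan-1-one F7. 1,4-Addition of Et2AlC≡CSiMe3 to this s-cis enone, followed by protonation of the aluminium enolate from the face opposite the axial vinyl group, should give the cis ketone (2S,3R,5S)-3-ethenyl-3-methyl-5-(prop-1-en-2-yl)-2-[3-(trimethylsilyl)prop-2-yn-1-yl]cyclohexan-1-one F8. K2CO3 in MeOH removes the silyl group and returns to 8.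

Further compounds
F1 | step 9 | (1S,2S,3R,5R,6R)-6-(acetyloxy)-3-ethenyl-3-methyl-2-(2-oxopropyl)-5-(prop-1-en-2-yl)cyclohexyl 3-methylbut-2-enoate | C=C(C)[C@H]1C[C@@](C=C)(C)[C@H](CC(C)=O)[C@H](OC(=O)C=C(C)C)[C@@H]1OC(C)=O
F2 | step 9 | (1S,2S,3R,5R,6R)-6-(acetyloxy)-3-ethenyl-3-methyl-5-(prop-1-en-2-yl)-2-(5,5,5-trifluoro-2,4-dioxopentyl)cyclohexyl 3-methylbut-2-enoate | C=C(C)[C@H]1C[C@@](C=C)(C)[C@H](CC(=O)CC(=O)C(F)(F)F)[C@H](OC(=O)C=C(C)C)[C@@H]1OC(C)=O
F3 | step 9 | (1S,2S,3R,5R,6R)-6-(acetyloxy)-2-(3-diazo-2-oxopropyl)-3-ethenyl-3-methyl-5-(prop-1-en-2-yl)cyclohexyl 3-methylbut-2-enoate | C=C(C)[C@H]1C[C@@](C=C)(C)[C@H](CC(=O)C=[N+]=[N-])[C@H](OC(=O)C=C(C)C)[C@@H]1OC(C)=O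
F4 | step 2 | {[(3S)-3-(2-iodopropan-2-yl)-5-methylcyclohexa-1,5-dien-1-yl]oxy}trimethylsilane | CC1=CC(O[Si](C)(C)C)=C[C@H](C1)C(C)(C)I
F5 | step 2 | {[(3S)-5-methyl-3-(prop-1-en-2-yl)cyclohexa-1,5-dien-1-yl]oxy}trimethylsilane | CC1=CC(O[Si](C)(C)C)=C[C@H](C1)C(C)=C
F6 | step 4 | (3R,5S)-2-[(dimethylamino)methyl]-3-ethenyl-3-methyl-5-(prop-1-en-2-yl)cyclohexan-1-one | C=C(C)[C@H]1C[C@@](C=C)(C)C(CN(C)C)C(=O)C1
F7 | step 4 | (3R,5S)-3-ethenyl-3-methyl-2-methylidene-5-(prop-1-en-2-yl)cyclohexan-1-one | C=C(C)[C@H]1C[C@@](C=C)(C)C(=C)C(=O)C1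
F8 | step 4 | (2S,3R,5S)-3-ethenyl-3-methyl-5-(prop-1-en-2-yl)-2-[3-(trimethylsilyl)prop-2-yn-1-yl]cyclohexan-1-one | C=C(C)[C@H]1C[C@@](C=C)(C)[C@H](CC#C[Si](C)(C)C)C(=O)C1
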